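We read the flask at 40 h, and that time means little until we hold it against a time of the flask itself.

| setting | summer | spring | flask |
|---|---|---|---|
| free monomer | 48 mM | 48 mM | 48 mM |
| pre-initiator | 1.2 mM | 4.8 mM | 2.4 mM |
| remark | run made earlier | run made earlier |  |
| time |  |  | 40 h |

| run | time / h | monomer in chains / % | free monomer / % |
|---|---|---|---|
| summer | 6.00 | 0.5 | 99.6 |
| summer | 12.0 | 1.5 | 98.9 |
| summer | 15.0 | 3.0 | 97.6 |
| summer | 25.0 | 5.1 | 94.7 |
| summer | 30.0 | 8.0 | 92.4 |
| summer | 40.0 | 12.6 | 87.1 |
| spring | 6.00 | 1.6 | 99.8 |
| spring | 12.0 | 4.5 | 95.1 |
| spring | 15.0 | 7.7 | 92.0 |
| spring | 25.0 | 20.0 | 79.8 |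
| spring | 30.0 | 25.3 | 73.0 |
| spring | 40.0 | 40.7 | 59.8 |

(readings scatter by 0.5 percentage points)

- the average divides the monomer in chains by the number of chains begun, living and dead together
- the analysis behind the earlier runs scatters by 0.5 percentage points, standard deviation
- the earlier runs do not show the number of chains; that part of a forecast is a guess

* average number of monomer units in a chain (chains begun, living or dead) at 40 h
* part of the free monomer that has reacted at 40 h

1. In both earlier runs the readings show minus the logarithm of the fraction of free monomer left growing about as time squared. From 25.0 h to 40.0 h it rises 2.54 times in the summer run and 2.28 times in the spring run, against 2.56 for the square.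

2. The flask holds twice the summer pre-initiator and half the spring pre-initiator. So for the flask we take the geometric mean of the two logarithms read at 40.0 h. We then define the ramp time, the time at which minus that logarithm reaches one while the square law holds. The mean gives a ramp time of 77.5 h.

3. Now the flask in slow motion, by our own reckoning. The momentary half-life of free monomer, a pseudo-first-order half-life, is ln(2) times the ramp time squared, over twice the time. At 4.00 h it is 520 h, and 0.266% has reacted. At 20.0 h it is 104 h, with 6.44% reacted. At 40 h it is 52.0 h, still longer than the time elapsed, with 23.4% reacted. What is about to matter is a bend: the rise in the spring run already reads below the square.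

4. The readings do not show the number of chains, so we give no chain length. The forecast gives 24% reacted, more than our figure, and chains of 14 units: “this is largely a guess”.

The flask gives 23.9% reacted and chains of 9.61 units on average.

    free monomer + initiator → living end + monomer in chains (k = 0.0578 M⁻¹ min⁻¹)
    free monomer + living end → monomer in chains + living end, rate k2*[living end]*[free monomer] (k = 0.218 M⁻¹ min⁻¹)
    monomer in chains + living end → free monomer + living end, rate k3*[living end] as long as [monomer in chains] is above zero (k = 0.00208 min⁻¹)
    pre-initiator ⇌ initiator (K = 0.570, k = 4.55 × 10⁻⁴ min⁻¹)

At 40.0 h the flask holds living end at 1.19 mM, half the pre-initiator charge. Its free monomer left, 76%, gives a ramp time of 76.5 h, beside our 77.5 h. The same charge read at 6.0 d stands at about twice the ramp time. There the square law gives 96.8% reacted, and that flask has reacted 75.7%.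

(The readings are simulated with made-up constants.)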